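The quinone ring is numbered from carbonyl C1, which lies between C2 (OMe) and C6 (chain). The oxygens at C2 and C4 are then meta-related and C6 carries the fatty chain. This is a 5-alkylresorcinol pattern, with the C1 oxygen as a late addition, so the route rests on cutting ring bond C5–C6. The precursor is an open-chain di-tert-butyl 3,5,7-trioxodocosanedioate, assembled from a six-carbon diketo ester trianion and a sixteen-carbon Weinreb amide. Aldol attack of its C2 methylene on the C7 ketone forms the only carbocycle, aromatises it and sets oxygens, chain and a removable carboxyl in place. Chelation-guided O-methylation, acidolysis with decarboxylation, and para-oxidation complete the target.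

Key step: step 4

Remark: hexadecanedioic acid mono-tert-butyl ester is taken as a purchasable building block (it is sold for peptide lipidation), which avoids a statistical monoesterification; all polycarbonyl compounds are drawn as keto tautomers although they are largely enolised.

Step 1
Reactants: 1 tert-butyl acetoacetate; 2 N-methoxy-N-methylacetamide
Product: 4 tert-butyl 3,5-dioxohexanoate, via dilithio dianion 3 (not isolated)
Conditions: LiN(iPr)2 (2.1 equiv), THF, 0 °C; 2, −78 to 0 °C; 1 M HCl quench
Reagents that add atoms: none
Why: This is a γ-acylation of a β-keto ester dianion combined with the Weinreb ketone synthesis, in which the last-formed terminal carbanion is the most nucleophilic site and the N-methoxy-N-methyl amide holds the adduct as a lithium chelate until the quench, so that neither double addition nor proton quench by the acidic product should occur.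

Step 2
Reactants: 5 hexadecanedioic acid mono-tert-butyl ester (16-tert-butoxy-16-oxohexadecanoic acid)
Product: 7 tert-butyl 16-[methoxy(methyl)amino]-16-oxohexadecanoate, via acyl imidazolide 6 (not isolated)
Conditions: CDI (1.1 equiv), CH2Cl2, rt; MeNHOMe·HCl (1.3 equiv), rt
Reagents that add atoms: N,O-dimethylhydroxylamine hydrochloride, CNOC.Cl; 1,1'-carbonyldiimidazole, O=C(n1ccnc1)n1ccnc1 (its imidazolyl group stays only in 6)
Why: Carbonyldiimidazole activation followed by aminolysis (Weinreb amide formation) runs under near-neutral conditions that leave the tert-butyl ester untouched, and the hydrochloride supplies the proton that lets imidazole leave.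

Step 3
Reactants: 4 tert-butyl 3,5-dioxohexanoate; 7 tert-butyl 16-[methoxy(methyl)amino]-16-oxohexadecanoate
Product: 9 di-tert-butyl 3,5,7-trioxodocosanedioate, via trilithio trianion 8 (not isolated)
Conditions: 4 (1.5 equiv), LiN(iPr)2 (3.05 equiv per 4), THF, −78 to 0 °C; 7, −78 to −10 °C; AcOH quench at −78 °C; cold extractive work-up, crude 9 used directly
Reagents that add atoms: none
Why: This is a terminal C-acylation of a β,δ-diketo ester 2,4,6-trianion, in which the C6 carbanion formed last is the most reactive site, the Weinreb amide stores the adduct as a chelated tetrahedral alkoxide until the cold quench so that the acidic product never meets unreacted trianion, and both tert-butyl esters are too hindered to be attacked.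

Step 4
Reactants: 9 di-tert-butyl 3,5,7-trioxodocosanedioate
Product: 11 tert-butyl 2-(15-tert-butoxy-15-oxopentadecyl)-4,6-dihydroxybenzoate, via cyclic ketol 10 (not isolated)
Conditions: NaOAc (5 equiv), AcOH (1 equiv), MeOH–THF (1:1), argon, rt to 40 °C
Reagents that add atoms: none
Why: Acetate reversibly enolises 9; its resting anions sit at C4 and C6, the methylenes between two ketones, but these have no six-membered aldol available, so ring formation runs through the less populated form in which C2 (between the ester and the C3 ketone) is the nucleophilic enolate carbon and C7 is a free ketone, giving ketol 10. Loss of water from the tertiary carbinol of 10 and enolisation of the C3 and C5 carbonyls are irreversible and pull all preceding equilibria towards arene 11, the new bond C2–C7 being ring bond C5–C6 of the target. The closest known reaction type is the buffer-induced intramolecular aldol condensation with aromatisation of 3,5,7-triketo esters and acids to 6-substituted 2,4-dihydroxybenzoates. The single ring, the six-membered carbocycle C2–C7, closes in a 6-(enolendo)-exo-trig mode (6-(enolexo)-exo-trig if the ester enolate is drawn), both favoured; the two stereocentres of 10 are transient and none remains. The selectivity needed is aldol closure over attack of C6 or of an enol oxygen on the C1 ester (acylphloroglucinol or 4-hydroxy-2-pyranone) and over acid-driven 4-pyranone formation. The substrate secures it through the hindered tert-butyl ester with its poor leaving group, while the near-neutral buffer avoids both the polyanions that favour Claisen closure in strong alkali and the acidity that favours pyranones, and C8 is far too weakly acidic to attack C3.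

Step 5
Reactants: 11 tert-butyl 2-(15-tert-butoxy-15-oxopentadecyl)-4,6-dihydroxybenzoate
Product: 12 tert-butyl 2-(15-tert-butoxy-15-oxopentadecyl)-6-hydroxy-4-methoxybenzoate
Conditions: MeI (1.05 equiv), K2CO3 (1.1 equiv), acetone, rt
Reagents that add atoms: iodomethane, CI
Why: In this Williamson etherification under weak base, the 4-OH para to the ester is the more acidic and unhindered phenol, whereas the 6-OH is locked in a six-membered hydrogen-bond chelate with the ester carbonyl and should not react with one equivalent of MeI.

Step 6
Reactants: 12 tert-butyl 2-(15-tert-butoxy-15-oxopentadecyl)-6-hydroxy-4-methoxybenzoate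
Product: 14 phenol acid 15-(3-hydroxy-5-methoxyphenyl)pentadecanoic acid, via salicylic diacid 13 (not isolated)
Conditions: CF3CO2H–CH2Cl2 (1:1), Et3SiH (3 equiv), rt; evaporate; xylene, 140 °C; aqueous work-up
Reagents that add atoms: none
Why: Acidolysis of both tert-butyl esters by alkyl–oxygen fission (AAL1) is indifferent to the steric shielding that makes 2,6-disubstituted benzoates hard to saponify, Et3SiH reduces the tert-butyl cations to isobutane before they can alkylate the electron-rich ring, and the freed 6-alkyl-4-methoxysalicylic acid 13 undergoes thermal protodecarboxylation (ipso protonation ortho to OH and para to OMe) while the aliphatic acid is inert.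

Step 7
Reactants: 14 phenol acid 15-(3-hydroxy-5-methoxyphenyl)pentadecanoic acid
Product: 15 target quinone 15-(5-methoxy-3,6-dioxocyclohexa-1,4-dien-1-yl)pentadecanoic acid
Conditions: (KSO3)2NO (2.5 equiv), KH2PO4–Na2HPO4 buffer (pH 7), H2O–acetone, rt, dark; then acidify to pH 3 and extract
Reagents that add atoms: potassium nitrosodisulfonate (KSO3)2NO, [K+].[K+].[O]N(S(=O)(=O)[O-])S(=O)(=O)[O-]
Why: In this Teuber oxidation one nitroxyl radical abstracts the phenolic hydrogen, a second couples through its oxygen at the open para carbon between OMe and chain, and loss of HN(SO3K)2 gives the para-quinone, a conversion established for 5-alkyl-3-methoxyphenols, with the carboxylate keeping the substrate dissolved and staying inert.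

Compound list
1 | tert-butyl acetoacetate (tert-butyl 3-oxobutanoate) | CC(=O)CC(=O)OC(C)(C)C | starting material
2 | N-methoxy-N-methylacetamide | CON(C)C(C)=O | starting material
3 | dilithio dianion of 1 (dilithium 1-tert-butoxybuta-1,3-diene-1,3-diolate) | [Li+].[Li+].C=C([O-])C=C([O-])OC(C)(C)C | intermediate
4 | tert-butyl 3,5-dioxohexanoate | CC(=O)CC(=O)CC(=O)OC(C)(C)C | intermediate
5 | hexadecanedioic acid mono-tert-butyl ester (16-tert-butoxy-16-oxohexadecanoic acid) | OC(=O)CCCCCCCCCCCCCCC(=O)OC(C)(C)C | starting material
6 | tert-butyl 16-(1H-imidazol-1-yl)-16-oxohexadecanoate | O=C(CCCCCCCCCCCCCCC(=O)OC(C)(C)C)n1ccnc1 | intermediate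
7 | tert-butyl 16-[methoxy(methyl)amino]-16-oxohexadecanoate | CON(C)C(=O)CCCCCCCCCCCCCCC(=O)OC(C)(C)C | intermediate
8 | trilithio trianion of 4 (trilithium 1-tert-butoxyhexa-1,3,5-triene-1,3,5-triolate) | [Li+].[Li+].[Li+].C=C([O-])C=C([O-])C=C([O-])OC(C)(C)C | intermediate
9 | di-tert-butyl 3,5,7-trioxodocosanedioate | CC(C)(C)OC(=O)CC(=O)CC(=O)CC(=O)CCCCCCCCCCCCCCC(=O)OC(C)(C)C | intermediate
10 | tert-butyl 2-(15-tert-butoxy-15-oxopentadecyl)-2-hydroxy-4,6-dioxocyclohexane-1-carboxylate (mixture of stereoisomers, transient) | CC(C)(C)OC(=O)C1C(=O)CC(=O)CC1(O)CCCCCCCCCCCCCCC(=O)OC(C)(C)C | intermediate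
11 | tert-butyl 2-(15-tert-butoxy-15-oxopentadecyl)-4,6-dihydroxybenzoate | CC(C)(C)OC(=O)c1c(O)cc(O)cc1CCCCCCCCCCCCCCC(=O)OC(C)(C)C | intermediate
12 | tert-butyl 2-(15-tert-butoxy-15-oxopentadecyl)-6-hydroxy-4-methoxybenzoate | COc1cc(O)c(C(=O)OC(C)(C)C)c(CCCCCCCCCCCCCCC(=O)OC(C)(C)C)c1 | intermediate
13 | 2-(14-carboxytetradecyl)-6-hydroxy-4-methoxybenzoic acid | COc1cc(O)c(C(=O)O)c(CCCCCCCCCCCCCCC(=O)O)c1 | intermediate
14 | 15-(3-hydroxy-5-methoxyphenyl)pentadecanoic acid | COc1cc(O)cc(CCCCCCCCCCCCCCC(=O)O)c1 | intermediate
15 | 15-(5-methoxy-3,6-dioxocyclohexa-1,4-dien-1-yl)pentadecanoic acid (achiral) | COC1=CC(=O)C=C(CCCCCCCCCCCCCCC(=O)O)C1=O | target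

Total step count: 7. Longest linear sequence: 6 (steps 2 to 7 from 5, or equally step 1 and steps 3 to 7 from 1).

Steps most likely to fail

**Step 3.**
- What may go wrong:
  - proton transfer from the α-methylene of 7 to the very basic terminal carbanion of 8;
  - an incomplete third deprotonation of 4, which diverts acylation to C4 or to oxygen;
  - premature cyclisation of the labile product during work-up.
- Fallback, setting out from 7 and coming back at 9. The triply charged nucleophile is exchanged for a dianion whose ester end is masked as a dioxinone. Commercial 2,2,6-trimethyl-4H-1,3-dioxin-4-one is deprotonated (LiN(SiMe3)2, THF, −78 °C) to lithium 2,2-dimethyl-6-methylidene-6H-1,3-dioxin-4-olate F1. Acetyl chloride C-acetylates F1 to 2,2-dimethyl-6-(2-oxopropyl)-4H-1,3-dioxin-4-one F2. Two equivalents of LiN(iPr)2 convert F2 into the dilithio dianion of the keto-dioxinone F3. F3 should be acylated at its terminal carbon by 7, after an AcOH quench, to tert-butyl 19-(2,2-dimethyl-4-oxo-4H-1,3-dioxin-6-yl)-16,18-dioxononadecanoate F4. Heating F4 in toluene at 110 °C with excess tert-butanol expels acetone by a retro-hetero-Diels–Alder reaction. This gives the acylketene tert-butyl 16,18,20,22-tetraoxodocos-21-enoate F5, which the alcohol traps to deliver 9 for step 4.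

**Step 4.**
- What may go wrong:
  - acyl substitution at C1 by C6 or by an enol oxygen;
  - cyclodehydration of the triketone array to a pyranone;
  - retro-Claisen fragmentation;
  - stalling at the ketol stage.
- Fallback, setting out from 5 and coming back at 14. The arene is bought instead of built, and the chain is attached by decarboxylative cross-coupling. This removes exactly the carboxyl carbon that the aldol route turns into the chain-bearing ring carbon. 5 is esterified with N-hydroxyphthalimide (N,N'-diisopropylcarbodiimide, DMAP, CH2Cl2) to 1-tert-butyl 16-(1,3-dioxoisoindolin-2-yl) hexadecanedioate F6. Nickel-catalysed reductive coupling with 1-iodo-3,5-dimethoxybenzene (NiBr2(MeOCH2CH2OMe), 4,4'-di-tert-butyl-2,2'-bipyridine, Zn, N,N-dimethylacetamide, rt) should give tert-butyl 15-(3,5-dimethoxyphenyl)pentadecanoate F7. CF3CO2H and Et3SiH in CH2Cl2 free 15-(3,5-dimethoxyphenyl)pentadecanoic acid F8. NaSEt in DMF at 140 °C removes one of the two equivalent methyl groups by SN2 attack. It should stop there, because the phenoxide formed shuts down the second cleavage, and this gives 14.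

**Step 7.**
- What may go wrong:
  - slow or incomplete oxidation because the long-chain carboxylate aggregates in the aqueous buffer;
  - radical coupling at an ortho carbon;
  - base- or light-induced degradation of the methoxyquinone during a long reaction.
- Fallback, setting out from 14 and coming back at 15. The para oxygen is brought in through nitrogen by ionic chemistry in alcoholic solution. Nitrosation (NaNO2, aqueous HCl–EtOH, 0 °C) attacks 3,5-disubstituted phenols para to the hydroxyl. It should give 15-(5-hydroxy-3-methoxy-2-nitrosophenyl)pentadecanoic acid F9, the tautomer of the quinone monooxime. Reduction (Na2S2O4, aqueous EtOH) gives 15-(2-amino-5-hydroxy-3-methoxyphenyl)pentadecanoic acid F10. FeCl3 in dilute aqueous HCl oxidises it to the quinone imine 15-(6-imino-5-methoxy-3-oxocyclohexa-1,4-dien-1-yl)pentadecanoic acid F11, which hydrolyses in the same flask to 15.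

Further compounds
F1 | step 3 | lithium 2,2-dimethyl-6-methylidene-6H-1,3-dioxin-4-olate | [Li+].C=C1C=C([O-])OC(C)(C)O1
F2 | step 3 | 2,2-dimethyl-6-(2-oxopropyl)-4H-1,3-dioxin-4-one | CC(=O)CC1=CC(=O)OC(C)(C)O1
F3 | step 3 | dilithio dianion of the keto-dioxinone | [Li+].[Li+].C=C([O-])C=C1C=C([O-])OC(C)(C)O1
F4 | step 3 | tert-butyl 19-(2,2-dimethyl-4-oxo-4H-1,3-dioxin-6-yl)-16,18-dioxononadecanoate | CC(C)(C)OC(=O)CCCCCCCCCCCCCCC(=O)CC(=O)CC1=CC(=O)OC(C)(C)O1
F5 | step 3 | tert-butyl 16,18,20,22-tetraoxodocos-21-enoate (acylketene) | O=C=CC(=O)CC(=O)CC(=O)CCCCCCCCCCCCCCC(=O)OC(C)(C)C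
F6 | step 4 | 1-tert-butyl 16-(1,3-dioxoisoindolin-2-yl) hexadecanedioate | CC(C)(C)OC(=O)CCCCCCCCCCCCCCC(=O)ON1C(=O)c2ccccc2C1=O
F7 | step 4 | tert-butyl 15-(3,5-dimethoxyphenyl)pentadecanoate | COc1cc(OC)cc(CCCCCCCCCCCCCCC(=O)OC(C)(C)C)c1
F8 | step 4 | 15-(3,5-dimethoxyphenyl)pentadecanoic acid | COc1cc(OC)cc(CCCCCCCCCCCCCCC(=O)O)c1
F9 | step 7 | 15-(5-hydroxy-3-methoxy-2-nitrosophenyl)pentadecanoic acid | COc1cc(O)cc(CCCCCCCCCCCCCCC(=O)O)c1N=O
F10 | step 7 | 15-(2-amino-5-hydroxy-3-methoxyphenyl)pentadecanoic acid | COc1cc(O)cc(CCCCCCCCCCCCCCC(=O)O)c1N
F11 | step 7 | 15-(6-imino-5-methoxy-3-oxocyclohexa-1,4-dien-1-yl)pentadecanoic acid | COC1=CC(=O)C=C(CCCCCCCCCCCCCCC(=O)O)C1=N
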